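Do I wait 140 h? The north flask gets the charge of the north-west run, and I must decide whether the long wait buys anything.

| flask | starting material | time |
|---|---|---|
| north-west | 0.150 M |  |
| south | 0.0900 M |  |
| north-east | 0.220 M |  |
| north | 0.150 M | 140 h |

| run | time / h | [starting material] / M |
|---|---|---|
| north-west run | 1.7 | 0.1368 |
| north-west run | 5.0 | 0.1165 |
| north-west run | 9.6 | 0.1009 |
| north-west run | 15 | 0.0871 |
| north-west run | 22 | 0.0746 |
| north-west run | 29 | 0.0638 |
| north-west run | 37 | 0.0639 |
| north-west run | 46 | 0.0616 |
| south run | 1.7 | 0.0817 |
| south run | 5.0 | 0.0697 |
| south run | 9.6 | 0.0573 |
| south run | 15 | 0.0505 |
| south run | 22 | 0.0417 |
| south run | 29 | 0.0400 |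
| south run | 37 | 0.0405 |
| south run | 46 | 0.0369 |
| north-east run | 1.7 | 0.2053 |
| north-east run | 5.0 | 0.1746 |
| north-east run | 9.6 | 0.1473 |
| north-east run | 15 | 0.1234 |
| north-east run | 22 | 0.1057 |
| north-east run | 29 | 0.0950 |
| north-east run | 37 | 0.0887 |
| north-east run | 46 | 0.0872 |

(readings scatter by 0.002 M)

* reaction order in [starting material] at the outset, round the charge of the north-west run, defined at two percent of the starting material turned into product (one fixed amount of product, the same in the runs compared)
* the south run starts with 0.0600 M less of starting material than the north-west run, and with no product. Compared where both hold the same amount of starting material, once fifteen percent of what the south run was charged with has turned into product, is the south run faster, slower or alike (within a tenth)?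
* starting material in the north run at 140 h, as a share of the starting material charged

- Overall: starting material -> product.
- Constant volume, constant temperature.
- An order is taken over about fifteen percent of the charge, up and down.

At 46 h the readings stand at 41.1%, 41.0% and 39.6% of the charge in the north-west, south and north-east runs. A common share suggests a reversible change of equal order each way. I try first order each way, for which the rate falls in a straight line with the amount of starting material and reaches zero at equilibrium.

So I set one rate against another, and time drops out. In the north-east run, starting material goes at 0.00908 M h⁻¹ near 0.197 M, and at 0.00335 M h⁻¹ near 0.127 M. The line through these two reaches zero at 0.0850 M. That reading is 38.6% of the north-east charge. I call it the stall share, the part of a charge left as starting material when the rate reaches zero.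

For the north flask it gives 0.0580 M. The north-west run held 0.0616 M at 46 h, so the wait buys 0.00360 M, about twice the scatter. I keep the charge and expect the stall share at 140 h. By 5.0 h the north-west, south and north-east runs have lost 22.3%, 22.6% and 20.6% of their charges, so the early rate roughly scales with the charge, and I take order one. At equal amounts, the south run stands further above its stall, which lies lower, so I say faster.

The forecast gives order 0.9, faster and 41%, on the ground that “The three runs level off at about the same fraction of the charge”. Its share is higher than mine, and its order is lower than my one.

The north flask holds 38.5% of its charge at 140 h, 0.10 percentage points below my stall share. The order comes out at 1.0, and product reaches half of the charge at 20.6 h in the north-west run, 20.6 h in the south run and 20.6 h in the north-east run.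

    starting material ⇌ product (0.05004 h⁻¹, 0.03128 h⁻¹)

Now I use the share on the south run. At 0.0765 M of starting material, the south run stands 0.0417 M above its stall and the north-west run 0.0185 M above its own, a ratio of 2.25. The south run is faster there, at 2.2 times the north-west rate.

All runs come from a simulation with made-up constants; scatter was added.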